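**Retrosynthetic overview**
1. Target 20 comes from 18 by oxidative O-demethylation and reduction; 18 comes from 17 by one hydrogenation that also turns ArC(=O) into ArCH2 and frees the acid.
2. 17 comes from the acyclic triene-dione 16 by an intramolecular Diels–Alder reaction: rings A and B form together (bonds C5–C10 and C8–C9) and C5, C8, C9, C10 are set at once; the arene is bought.
3. 16 is a 1,6-dicarbonyl compound; its key bond C1–C10 joins the β-carbon of a ketone (homoenolate from cyclopropanol 14) to the β-carbon of bromo enone 5, two natively electrophilic carbons.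
4. 14 comes from but-3-yn-1-ol (carboalumination/coupling, oxidation, Michael addition, Kulinkovich); 5 comes from 4-methoxy-2-methylphenol (Fries, benzylation, formylation/bromination).

Atom labels (target): decalin C1–C10 with C5/C10 at the ring fusion, C3 the ketone, C4 bearing the propanoic acid chain, C8 the secondary methyl, C9 the methyl and the benzylic carbon C11; ring A is the ketone ring, ring B the trimethyl ring.

Assumption: the enantiomer of the oxazaborolidinium catalyst in step 9 is the one that gives the configuration drawn. The side-chain stereocentre (C4) is carried as a racemate/epimer mixture until step 10, where it equilibrates.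

**Route**

Step 1
Reactants: 1 4-methoxy-2-methylphenol
Product: 2 1-(2-hydroxy-5-methoxy-3-methylphenyl)propan-1-one
Conditions: (EtCO)2O, TfOH (20 mol %), 80 °C
Reagents that add atoms: propanoic anhydride CCC(=O)OC(=O)CC
Why: O-acylation and acid-catalysed Fries rearrangement deliver the acyl group to the only free ortho position of the phenol, since the para position carries OMe.

Step 2
Reactants: 2 1-(2-hydroxy-5-methoxy-3-methylphenyl)propan-1-one
Product: 3 1-[2-(benzyloxy)-5-methoxy-3-methylphenyl]propan-1-one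
Conditions: BnBr, K2CO3, DMF, 60 °C
Reagents that add atoms: benzyl bromide BrCc1ccccc1
Why: Williamson etherification masks the phenol, which would otherwise close to a chromone in step 3, with a group that step 10 removes by hydrogenolysis.

Step 3
Reactants: 3 1-[2-(benzyloxy)-5-methoxy-3-methylphenyl]propan-1-one
Product: 5 (2E)-1-[2-(benzyloxy)-5-methoxy-3-methylphenyl]-3-bromo-2-methylprop-2-en-1-one, via sodium formyl enolate 4 (not isolated)
Conditions: NaH, HCO2Et, THF, 0 °C to rt; then (COBr)2, CH2Cl2, −20 to 0 °C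
Reagents that add atoms: ethyl formate CCOC=O; oxalyl bromide BrC(=O)C(=O)Br
Why: Claisen formylation of the ethyl ketone followed by deoxybromination of the enolate gives the β-bromo enone, expected to equilibrate under the HBr present to the E isomer (Br anti to the aroyl group).

Step 4
Reactants: 6 but-3-yn-1-ol, 7 (1E)-1-bromoprop-1-ene
Product: 9 (3E,5E)-3-methylhepta-3,5-dien-1-ol, via alkenylalane 8 (not isolated)
Conditions: Me3Al, Cp2ZrCl2 (25 mol %), CH2Cl2, 0 °C to rt; then 7, Pd(PPh3)4 (5 mol %), THF, rt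
Reagents that add atoms: trimethylaluminium C[Al](C)C
Why: Negishi zirconium-catalysed syn-carboalumination places Me and Al cis on the alkyne and the stereoretentive palladium-catalysed alkenyl–alkenyl coupling then gives the (3E,5E)-diene.

Step 5
Reactants: 9 (3E,5E)-3-methylhepta-3,5-dien-1-ol
Product: 11 methyl (3E,5E)-3-methylhepta-3,5-dienoate, via dienoic acid 10 (not isolated)
Conditions: TEMPO (20 mol %), PhI(OAc)2, MeCN–H2O, rt; then TMSCHN2, MeOH–toluene, 0 °C
Reagents that add atoms: water O; (trimethylsilyl)diazomethane C[Si](C)(C)C=[N+]=[N-]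
Why: TEMPO/iodane oxidation of the primary alcohol to the acid and diazoalkane esterification are both near-neutral, so the diene stays out of conjugation with the carbonyl.

Step 6
Reactants: 11 methyl (3E,5E)-3-methylhepta-3,5-dienoate, 12 tert-butyl prop-2-enoate
Product: 13 5-tert-butyl 1-methyl 2-[(2E,4E)-hexa-2,4-dien-2-yl]pentanedioate (racemic)
Conditions: LiN(iPr)2, THF, −78 °C; then 12, −78 °C; NH4Cl
Reagents that add atoms: none
Why: The lithium trienolate undergoes Michael addition through its α-carbon, installing the propanoate chain at C4 without touching the diene geometry; the new stereocentre is racemic and is corrected in step 10.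

Step 7
Reactants: 13 5-tert-butyl 1-methyl 2-[(2E,4E)-hexa-2,4-dien-2-yl]pentanedioate
Product: 14 tert-butyl (5E,7E)-4-(1-hydroxycyclopropyl)-5-methylnona-5,7-dienoate (racemic)
Conditions: EtMgBr (slow addition), Ti(OiPr)4 (30 mol %), THF, 0 °C to rt
Reagents that add atoms: ethylmagnesium bromide CC[Mg]Br
Why: Kulinkovich cyclopropanation converts only the methyl ester into the cyclopropanol (the tert-butyl ester is too hindered), which is the latent homoenolate of the C3 ketone.

Step 8
Reactants: 14 tert-butyl (5E,7E)-4-(1-hydroxycyclopropyl)-5-methylnona-5,7-dienoate, 5 (2E)-1-[2-(benzyloxy)-5-methoxy-3-methylphenyl]-3-bromo-2-methylprop-2-en-1-one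
Product: 16 tert-butyl (5E,7E)-4-{(4E)-6-[2-(benzyloxy)-5-methoxy-3-methylphenyl]-5-methyl-6-oxohex-4-enoyl}-5-methylnona-5,7-dienoate (racemic), via zinc cyclopropoxide 15 (not isolated)
Conditions: Et2Zn (0.5 equiv), THF, 0 °C; then 5, Pd(OAc)2 (5 mol %), XPhos (10 mol %), THF–DMA, 40 °C
Reagents that add atoms: none
Why: Strain-driven β-carbon elimination of the metal cyclopropoxide gives a ketone homoenolate, which couples with the alkenyl bromide with retention of geometry (Negishi-type homoenolate cross-coupling, an extension of the known aryl-halide and acyl-chloride cases), under base-free conditions that spare the acidic C4–H.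

Step 9
Reactants: 16 tert-butyl (5E,7E)-4-{(4E)-6-[2-(benzyloxy)-5-methoxy-3-methylphenyl]-5-methyl-6-oxohex-4-enoyl}-5-methylnona-5,7-dienoate
Product: 17 tert-butyl 3-[(4aS,5S,6S,8aR)-5-[2-(benzyloxy)-5-methoxy-3-methylbenzoyl]-5,6,8a-trimethyl-2-oxo-1,2,3,4,4a,5,6,8a-octahydronaphthalen-1-yl]propanoate (mixture of C1 epimers)
Conditions: B-o-tolyl oxazaborolidine from diphenylprolinol (20 mol %; enantiomer chosen for the configuration of 17), Tf2NH (18 mol %), CH2Cl2, −40 to 0 °C
Reagents that add atoms: none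
Why: Proposed new method: the cationic oxazaborolidine binds the aryl enone carbonyl and lowers its LUMO, and the tethered (E,E)-diene adds through the carbonyl-endo, tether-anti chair transition state, which by the Alder rule puts the C8 methyl cis to the aroyl group and trans to the C9 methyl and gives the trans ring fusion with the angular C5 methyl, while the catalyst shields one enone face and so fixes the absolute configuration of C5, C8, C9 and C10 for both C4 epimers; the closest known reaction type is the oxazaborolidinium-catalysed enantioselective intramolecular Diels–Alder reaction of triene ketones and aldehydes.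

Step 10
Reactants: 17 tert-butyl 3-[(4aS,5S,6S,8aR)-5-[2-(benzyloxy)-5-methoxy-3-methylbenzoyl]-5,6,8a-trimethyl-2-oxo-1,2,3,4,4a,5,6,8a-octahydronaphthalen-1-yl]propanoate
Product: 18 3-[(1S,4aR,5S,6S,8aR)-5-[(2-hydroxy-5-methoxy-3-methylphenyl)methyl]-5,6,8a-trimethyl-2-oxodecahydronaphthalen-1-yl]propanoic acid
Conditions: H2 (4 atm), Pd/C, AcOH–TFA (10:1), 40 °C
Reagents that add atoms: none
Why: Catalytic hydrogenation saturates the ring alkene and removes the benzyl ether, the freed ortho-hydroxyaryl ketone is hydrogenolysed to ArCH2 through its benzylic alcohol and ortho-quinone methide while the dialkyl ketone survives, and the acid cleaves the tert-butyl ester and epimerises the centre next to the ketone to the more stable equatorial (1S) configuration (estimated at only about 3–5:1, so the minor epimer is separated and re-equilibrated).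

Step 11
Reactants: 18 3-[(1S,4aR,5S,6S,8aR)-5-[(2-hydroxy-5-methoxy-3-methylphenyl)methyl]-5,6,8a-trimethyl-2-oxodecahydronaphthalen-1-yl]propanoic acid
Product: 20 3-[(1S,4aR,5S,6S,8aR)-5-[(2,5-dihydroxy-3-methylphenyl)methyl]-5,6,8a-trimethyl-2-oxodecahydronaphthalen-1-yl]propanoic acid, via quinone 19 (not isolated)
Conditions: (NH4)2Ce(NO3)6, MeCN–H2O, 0 °C; then Na2S2O4, H2O–EtOAc, rt
Reagents that add atoms: water O
Why: Oxidative demethylation of the para-methoxyphenol gives the benzoquinone (water supplies the new carbonyl oxygen, methanol leaves) and dithionite reduces it to the hydroquinone without touching ketone, acid or stereocentres.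

**Compound list**
1 | 4-methoxy-2-methylphenol | COc1ccc(O)c(C)c1 | starting material
2 | 1-(2-hydroxy-5-methoxy-3-methylphenyl)propan-1-one | COc1cc(C)c(O)c(c1)C(=O)CC | intermediate
3 | 1-[2-(benzyloxy)-5-methoxy-3-methylphenyl]propan-1-one | COc1cc(C)c(OCc2ccccc2)c(c1)C(=O)CC | intermediate
4 | sodium 3-[2-(benzyloxy)-5-methoxy-3-methylphenyl]-2-methyl-3-oxoprop-1-en-1-olate | COc1cc(C)c(OCc2ccccc2)c(c1)C(=O)C(C)=C[O-].[Na+] | intermediate
5 | (2E)-1-[2-(benzyloxy)-5-methoxy-3-methylphenyl]-3-bromo-2-methylprop-2-en-1-one | COc1cc(C)c(OCc2ccccc2)c(c1)C(=O)/C(C)=C/Br | intermediate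
6 | but-3-yn-1-ol | OCCC#C | starting material
7 | (1E)-1-bromoprop-1-ene | C/C=C/Br | starting material
8 | dimethyl{(1E)-4-[(dimethylalumanyl)oxy]-2-methylbut-1-en-1-yl}alumane | C[Al](C)/C=C(\C)CCO[Al](C)C | intermediate
9 | (3E,5E)-3-methylhepta-3,5-dien-1-ol | OCC/C(C)=C/C=C/C | intermediate
10 | (3E,5E)-3-methylhepta-3,5-dienoic acid | OC(=O)C/C(C)=C/C=C/C | intermediate
11 | methyl (3E,5E)-3-methylhepta-3,5-dienoate | COC(=O)C/C(C)=C/C=C/C | intermediate
12 | tert-butyl prop-2-enoate | C=CC(=O)OC(C)(C)C | starting material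
13 | 5-tert-butyl 1-methyl 2-[(2E,4E)-hexa-2,4-dien-2-yl]pentanedioate (racemic) | COC(=O)C(CCC(=O)OC(C)(C)C)/C(C)=C/C=C/C | intermediate
14 | tert-butyl (5E,7E)-4-(1-hydroxycyclopropyl)-5-methylnona-5,7-dienoate (racemic) | CC(C)(C)OC(=O)CCC(C1(O)CC1)/C(C)=C/C=C/C | intermediate
15 | zinc bis{1-[(5E,7E)-1-tert-butoxy-5-methyl-1-oxonona-5,7-dien-4-yl]cyclopropan-1-olate} | CC(C)(C)OC(=O)CCC(/C(C)=C/C=C/C)C1(CC1)O[Zn]OC1(CC1)C(CCC(=O)OC(C)(C)C)/C(C)=C/C=C/C | intermediate
16 | tert-butyl (5E,7E)-4-{(4E)-6-[2-(benzyloxy)-5-methoxy-3-methylphenyl]-5-methyl-6-oxohex-4-enoyl}-5-methylnona-5,7-dienoate (racemic) | COc1cc(C)c(OCc2ccccc2)c(c1)C(=O)/C(C)=C/CCC(=O)C(CCC(=O)OC(C)(C)C)/C(C)=C/C=C/C | intermediate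
17 | tert-butyl 3-[(4aS,5S,6S,8aR)-5-[2-(benzyloxy)-5-methoxy-3-methylbenzoyl]-5,6,8a-trimethyl-2-oxo-1,2,3,4,4a,5,6,8a-octahydronaphthalen-1-yl]propanoate (C1 epimers) | COc1cc(C)c(OCc2ccccc2)c(c1)C(=O)[C@]1(C)[C@H]2CCC(=O)C(CCC(=O)OC(C)(C)C)[C@]2(C)C=C[C@@H]1C | intermediate
18 | 3-[(1S,4aR,5S,6S,8aR)-5-[(2-hydroxy-5-methoxy-3-methylphenyl)methyl]-5,6,8a-trimethyl-2-oxodecahydronaphthalen-1-yl]propanoic acid | COc1cc(C)c(O)c(c1)C[C@]1(C)[C@H]2CCC(=O)[C@@H](CCC(=O)O)[C@]2(C)CC[C@@H]1C | intermediate
19 | 3-[(1S,4aR,5S,6S,8aR)-5,6,8a-trimethyl-5-[(5-methyl-3,6-dioxocyclohexa-1,4-dien-1-yl)methyl]-2-oxodecahydronaphthalen-1-yl]propanoic acid | CC1=CC(=O)C=C(C[C@]2(C)[C@H]3CCC(=O)[C@@H](CCC(=O)O)[C@]3(C)CC[C@@H]2C)C1=O | intermediate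
20 | 3-[(1S,4aR,5S,6S,8aR)-5-[(2,5-dihydroxy-3-methylphenyl)methyl]-5,6,8a-trimethyl-2-oxodecahydronaphthalen-1-yl]propanoic acid (CNP0167047.1) | Cc1cc(O)cc(C[C@]2(C)[C@H]3CCC(=O)[C@@H](CCC(=O)O)[C@]3(C)CC[C@@H]2C)c1O | target

**Step count and risks**
Total: 11 steps. Longest linear sequence: 8 steps (steps 4 to 11).

Most likely to fail, in order:

Step 9 (asymmetric cycloaddition). The diene terminus carries an inward methyl group, a second ketone competes for the catalyst, and the sense and level of induction are untested. The fallback sets out from 16 and gives up catalyst control. Heating 16 in toluene with BHT at 130 °C gives 17 together with its mirror-image adduct F3. The racemate is taken through the conditions of step 10 to 18 and the mirror-image acid F4. The acids are resolved by crystallising the 1-phenylethan-1-aminium salt F5 of 18 from ethanol (one enantiomer of the amine, whichever gives the less soluble salt with 18), and acidification returns the route at 18.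

Step 8 (homoenolate coupling). β-Hydride elimination of the alkylpalladium to a vinyl ketone, or poor transmetalation of the zinc cyclopropoxide, may win. The fallback sets out from 14 and makes that elimination product on purpose. Oxidative ring opening of 14 (Pd(OAc)2, pyridine, O2, toluene) gives the vinyl ketone F1. A nickel-catalysed reductive conjugate addition of bromo enone 5 to F1 (NiCl2(dme), neocuproine, Mn powder, Et3SiCl, DMF) gives the silyl enol ether F2. Mild acidic hydrolysis of F2 returns the route at 16.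

Step 10 (one-flask hydrogenolysis). The aryl ketone sits on a quaternary carbon and may stop at the ketone or carbinol stage. The fallback sets out from 17 and separates the tasks. Hydrogenation under neutral conditions (H2, Pd/C, EtOAc) saturates the alkene and removes the benzyl ether to give the hydroxyaryl ketone F6. Ionic hydrogenation of F6 (Et3SiH, TFA, CH2Cl2) then reduces the ortho-hydroxyaryl ketone to ArCH2 through the ortho-quinone methide, cleaves the tert-butyl ester and epimerises C1, returning the route at 18.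

**Further compounds**
F1 | step 8 | tert-butyl (5E,7E)-5-methyl-4-(prop-2-enoyl)nona-5,7-dienoate | CC(C)(C)OC(=O)CCC(C(=O)C=C)/C(C)=C/C=C/C
F2 | step 8 | tert-butyl (5E,7E)-4-{(4E)-6-[2-(benzyloxy)-5-methoxy-3-methylphenyl]-5-methyl-6-oxo-1-[(triethylsilyl)oxy]hexa-1,4-dien-1-yl}-5-methylnona-5,7-dienoate | COc1cc(C)c(OCc2ccccc2)c(c1)C(=O)/C(C)=C/CC=C(O[Si](CC)(CC)CC)C(CCC(=O)OC(C)(C)C)/C(C)=C/C=C/C
F3 | step 9 | tert-butyl 3-[(4aR,5R,6R,8aS)-5-[2-(benzyloxy)-5-methoxy-3-methylbenzoyl]-5,6,8a-trimethyl-2-oxo-1,2,3,4,4a,5,6,8a-octahydronaphthalen-1-yl]propanoate | COc1cc(C)c(OCc2ccccc2)c(c1)C(=O)[C@@]1(C)[C@@H]2CCC(=O)C(CCC(=O)OC(C)(C)C)[C@@]2(C)C=C[C@H]1C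
F4 | step 9 | 3-[(1R,4aS,5R,6R,8aS)-5-[(2-hydroxy-5-methoxy-3-methylphenyl)methyl]-5,6,8a-trimethyl-2-oxodecahydronaphthalen-1-yl]propanoic acid | COc1cc(C)c(O)c(c1)C[C@@]1(C)[C@@H]2CCC(=O)[C@H](CCC(=O)O)[C@@]2(C)CC[C@H]1C
F5 | step 9 | 1-phenylethan-1-aminium 3-[(1S,4aR,5S,6S,8aR)-5-[(2-hydroxy-5-methoxy-3-methylphenyl)methyl]-5,6,8a-trimethyl-2-oxodecahydronaphthalen-1-yl]propanoate (one amine enantiomer, its stereocentre left unspecified in the SMILES) | COc1cc(C)c(O)c(c1)C[C@]1(C)[C@H]2CCC(=O)[C@@H](CCC(=O)[O-])[C@]2(C)CC[C@@H]1C.CC([NH3+])c1ccccc1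
F6 | step 10 | tert-butyl 3-[(4aS,5S,6S,8aR)-5-(2-hydroxy-5-methoxy-3-methylbenzoyl)-5,6,8a-trimethyl-2-oxodecahydronaphthalen-1-yl]propanoate | COc1cc(C)c(O)c(c1)C(=O)[C@]1(C)[C@H]2CCC(=O)C(CCC(=O)OC(C)(C)C)[C@]2(C)CC[C@@H]1C
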